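I wanted to know how much target a flask holds at 10 min, and whether that number moves as [protic impurity] rises from 0.200 mM to 1.50 mM.

the same everywhere: substrate 16 mM; partner 20.8 mM; free catalyst 2.4 mM

| run | protic impurity | remark | time |
|---|---|---|---|
| alder | 0.10 mM | run made earlier |  |
| cedar | 1.1 mM | run made earlier |  |
| dawn | 0.200 mM |  | 10 min |
| autumn | 0.500 mM |  | 10 min |
| noon | 1.50 mM |  | 10 min |

- alder (time / min: target / %): 0.417: 1; 0.667: 3; 1.00: 1; 2.00: 8; 3.00: 14; 5.00: 26
- cedar (time / min: target / %): 0.333: 2; 1.00: 3; 2.00: 5; 2.50: 9; 4.00: 18; 5.00: 26

(readings scatter by 2 percentage points)

- "hardly changes" means that all values lie within two and a half points (for a concentration: within two and a half percent of the largest)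

* amount of target at the end, in percent of the substrate charged for dawn, autumn, noon, in this order
* how that number moves from the first to the last of them (falls all the way / rises all the way / rises, then falls / falls, then rises / hardly changes)

Two settings were in play, and I took them in turn. The first was time. Alder climbed from 8% at 2.00 min to 26% at 5.00 min. Drawn straight on, that line reached 56.0% at the end. I held this as an upper mark, since I expected the climb to slow as substrate was used.

The second was the impurity. Alder and cedar differed by 1.00 mM in [protic impurity], yet they read 26% and 26% at 5.00 min. So I read no loss of target. But a difference of two readings has a scatter of 2.8 percentage points. I scaled that scatter by the span of charges in question over the span between the two runs. This gave the impurity swing, the shift in target that the readings cannot exclude at one standard deviation: 3.7 points from dawn to noon. I assumed that it held at the end too. The shift I read at 5.00 min was 0 points, so I expected a flat row, though a swing of that size left the call open.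

The forecast gave 52%, 52% and 51%, which is lower than my line, and called the shape "hardly changes". Its ground was that “The impurity effect should be only a point or two”.

The flasks gave 50.2%, 49.9% and 48.9%: hardly changes.

    partner + protic impurity → quenched reagent (k = 41.0 M⁻¹ min⁻¹)
    substrate + catalyst intermediate A ⇌ catalyst intermediate B (K = 470 M⁻¹, k = 710 M⁻¹ min⁻¹)
    catalyst intermediate B → free catalyst + target (k = 0.760 min⁻¹)
    partner + free catalyst → catalyst intermediate A (k = 60.0 M⁻¹ min⁻¹)

From dawn to noon the target fell by 1.3 points, against a swing of 3.7 points. From autumn to noon it fell by 1 point, against a swing of 2.8 points. With partner taken at its charge, the pseudo-first-order half-life of the protic impurity in its step with partner was 0.813 min, far shorter than the 10 min of the run. At 5.00 min noon held 3.38% of its protic impurity, and at 10.0 min it held 1.50 mM of quenched reagent beside 49% of its partner.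

The data were computed on assumed constants, noise included.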